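**Strategy.** Each aryl ring is numbered so that C1 carries the ethylene bridge, C3 the bromine and C4/C5 the hydroxyls. The route rests on excising C3 from ring A and ring B: what remains, C4–C5–C6–C1–C2, is a 4-alkylcyclopentane-1,2-dione that is symmetric about C1. In the forward direction dibromocarbene is inserted into one enol-ether C=C bond (C2=C4) of each ring of a bis(2,3-disilyloxycyclopentadiene). A single operation thus enlarges both five-membered rings to benzene rings and brings in bromine already placed next to O4. The precursor is the tetrakis(TBS) dienol ether of 1,2-bis(3,4-dioxocyclopentyl)ethane, made and used cold.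

Key step: step 6

Remark: (cyclopent-3-en-1-yl)methanol is taken as a purchasable compound. The carbinol centres of 5 and the ring centres of 8 form as mixtures and are left uncontrolled, because all of them are erased before the target, which has no stereocentre.

**Step 1**
Reactants: 1 (cyclopent-3-en-1-yl)methanol
Product: 2 4-(bromomethyl)cyclopent-1-ene
Conditions: CBr4, PPh3, CH2Cl2, 0 °C to rt
Reagents that add atoms: carbon tetrabromide, BrC(Br)(Br)Br
Why: Appel reaction, in which the primary alcohol is activated as an alkoxyphosphonium ion and displaced by bromide under neutral conditions that leave the ring alkene untouched.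

**Step 2**
Reactants: 2 4-(bromomethyl)cyclopent-1-ene (two molar equivalents in all: one is converted into the Grignard reagent 3, the other serves as the electrophile)
Product: 4 1,2-di(cyclopent-3-en-1-yl)ethane, via (cyclopent-3-en-1-ylmethyl)magnesium bromide 3 (not isolated)
Conditions: Mg, THF, rt (first equivalent of 2); then second equivalent of 2, Li2CuCl4 (3 mol%), NMP, THF, 0 °C to rt
Reagents that add atoms: 4-(bromomethyl)cyclopent-1-ene (the second equivalent of 2, which supplies the other cyclopentenylmethyl half of 4), BrCC1CC=CC1
Why: Copper-catalysed sp3–sp3 cross-coupling of a primary alkyl Grignard reagent with a primary alkyl bromide joins two cyclopentenylmethyl units through the new CH2–CH2 bond; both partners carry the same group, so halogen–magnesium exchange cannot give a crossed product, and the remote ring alkene offers no favourable cyclisation.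

**Step 3**
Reactants: 4 1,2-di(cyclopent-3-en-1-yl)ethane
Product: 5 4,4′-(ethane-1,2-diyl)di(cyclopentane-1,2-diol), cis-diol in each ring
Conditions: OsO4 (1 mol%), NMO, acetone/H2O, rt
Reagents that add atoms: N-methylmorpholine N-oxide, C[N+]1([O-])CCOCC1; water, O
Why: Catalytic OsO4/NMO syn-dihydroxylation adds both oxygens to one face of each ring alkene, so each ring becomes a cis-diol; the face relative to the bridge-bearing carbon is not controlled and need not be, since step 4 oxidises all four carbinol centres.

**Step 4**
Reactants: 5 4,4′-(ethane-1,2-diyl)di(cyclopentane-1,2-diol)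
Product: 6 4,4′-(ethane-1,2-diyl)di(cyclopentane-1,2-dione), present mainly as its bis-enol
Conditions: (COCl)2, DMSO, CH2Cl2, −78 °C, 5 added in DMSO/CH2Cl2; Et3N, −78 to 0 °C
Reagents that add atoms: none
Why: Swern oxidation of the four secondary alcohols, a method that takes vicinal diols to 1,2-diones without glycol cleavage; each dione should then rest as its 2-hydroxycyclopent-2-enone tautomer.

**Step 5**
Reactants: 6 4,4′-(ethane-1,2-diyl)di(cyclopentane-1,2-dione)
Product: 7 1,2-bis[3,4-bis(tert-butyldimethylsilyloxy)cyclopenta-2,4-dien-1-yl]ethane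
Conditions: TBSOTf (4.4 equiv), Et3N, CH2Cl2, −78 to −20 °C; cold pentane/aq. NaHCO3 work-up, used at once
Reagents that add atoms: tert-butyldimethylsilyl triflate, CC(C)(C)[Si](C)(C)OS(=O)(=O)C(F)(F)F
Why: Soft enolisation with a silyl triflate and a tertiary amine: after O-silylation of each enol hydroxyl, silylation of the remaining carbonyl and removal of the less hindered α′ proton (CH2 next to C=O) by Et3N gives the cross-conjugated 2-silyloxydiene, as is known for cyclopent-2-enones, while the low temperature and the weak base keep the 1,5-hydrogen shift and deprotonation of the diene from setting in.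

**Step 6**
Reactants: 7 1,2-bis[3,4-bis(tert-butyldimethylsilyloxy)cyclopenta-2,4-dien-1-yl]ethane
Product: 9 1,2-bis[3-bromo-4,5-bis(tert-butyldimethylsilyloxy)phenyl]ethane, via bis(6,6-dibromobicyclo[3.1.0]hexene) adduct 8 (not isolated)
Conditions: CHBr3 (8 equiv), KOC(CH3)3 (8 equiv, added in portions), pentane, −30 to −10 °C
Reagents that add atoms: bromoform, BrC(Br)Br
Why: Bromoform is deprotonated by tert-butoxide and the tribromomethyl anion loses bromide to give electrophilic singlet CBr2, which adds in a concerted [2+1] fashion to one of the two equivalent, electron-rich silyl enol ether C=C bonds (C2=C4) of each ring, anti to the bridge, to give the 6,6-dibromobicyclo[3.1.0]hexene 8. The closest known reactions are the dihalocarbene ring expansion of cyclic silyl enol ethers to 2-halo-enones and the conversion of cyclopentadiene or indene into a halobenzene or 2-halonaphthalene with the same base. Each six-membered ring is closed by a thermally allowed disrotatory two-electron opening of the cyclopropane fusion bond C2–C4, concerted with loss of the endo bromide, which leaves C3 with its remaining bromine bonded to C2 and C4 in a cyclohexadienyl cation stabilised by the C4 oxygen; this arenium ion gives up the C1 proton to tert-butoxide and becomes the arene. No stereocentre survives in the product, so nothing has to be controlled there. The step needs site selectivity, one carbene per ring and no migration of the diene before addition: the mirror symmetry of each 2,3-disilyloxydiene through C1 makes both C=C bonds lead to the same arene, aromatisation removes the enol ether character and so shuts off a second addition, and migration is held back by working below −10 °C and by adding the base in portions to an excess of the far more acidic bromoform, so that free tert-butoxide does not build up next to the doubly allylic C1–H. The bulky TBS groups should favour proton loss over silyl loss from the arenium ion and keep all four oxygens protected.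

**Step 7**
Reactants: 9 1,2-bis[3-bromo-4,5-bis(tert-butyldimethylsilyloxy)phenyl]ethane
Product: 10 5,5′-(ethane-1,2-diyl)bis(3-bromobenzene-1,2-diol), the target
Conditions: KHF2, MeOH/THF, rt, argon
Reagents that add atoms: none
Why: Fluoride-mediated cleavage of phenolic silyl ethers with KHF2 in methanol, a mildly acidic medium in which the air-sensitive bromocatechol is never exposed to base and the aryl bromides are inert.

**Compound list**
1 | (cyclopent-3-en-1-yl)methanol | OCC1CC=CC1 | starting material
2 | 4-(bromomethyl)cyclopent-1-ene | BrCC1CC=CC1 | intermediate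
3 | (cyclopent-3-en-1-ylmethyl)magnesium bromide, not isolated | Br[Mg]CC1CC=CC1 | intermediate
4 | 1,2-di(cyclopent-3-en-1-yl)ethane | C1=CCC(CCC2CC=CC2)C1 | intermediate
5 | 4,4′-(ethane-1,2-diyl)di(cyclopentane-1,2-diol), cis-diol in each ring, mixture of isomers with the diol cis or trans to the bridge | O[C@H]1CC(CCC2C[C@H](O)[C@H](O)C2)C[C@H]1O | intermediate
6 | 4,4′-(ethane-1,2-diyl)di(cyclopentane-1,2-dione), mainly as the bis-enol | O=C1CC(CCC2CC(=O)C(=O)C2)CC1=O | intermediate
7 | 1,2-bis[3,4-bis(tert-butyldimethylsilyloxy)cyclopenta-2,4-dien-1-yl]ethane | CC(C)(C)[Si](C)(C)OC1=CC(CCC2C=C(O[Si](C)(C)C(C)(C)C)C(O[Si](C)(C)C(C)(C)C)=C2)C=C1O[Si](C)(C)C(C)(C)C | intermediate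
8 | 1,2-bis[6,6-dibromo-1,2-bis(tert-butyldimethylsilyloxy)bicyclo[3.1.0]hex-2-en-4-yl]ethane, mixture of diastereomers, not isolated | CC(C)(C)[Si](C)(C)OC1=CC(CCC2C=C(O[Si](C)(C)C(C)(C)C)C3(O[Si](C)(C)C(C)(C)C)C(Br)(Br)C23)C2C(Br)(Br)C12O[Si](C)(C)C(C)(C)C | intermediate
9 | 1,2-bis[3-bromo-4,5-bis(tert-butyldimethylsilyloxy)phenyl]ethane | CC(C)(C)[Si](C)(C)Oc1cc(CCc2cc(O[Si](C)(C)C(C)(C)C)c(O[Si](C)(C)C(C)(C)C)c(Br)c2)cc(Br)c1O[Si](C)(C)C(C)(C)C | intermediate
10 | 5,5′-(ethane-1,2-diyl)bis(3-bromobenzene-1,2-diol) | Oc1cc(CCc2cc(O)c(O)c(Br)c2)cc(Br)c1O | target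

Total step count: 7. Longest linear sequence: 7 steps (1 to 10).

**Steps most likely to fail**

1. Step 6. The diene may lose its identity before the carbene arrives, either by removal of the doubly allylic C1–H by tert-butoxide and reprotonation elsewhere or by a thermal 1,5-hydrogen shift, so that carbon is inserted into the wrong bond; alkoxide may also strip silyl groups. The fallback sets out from 5 and comes back at 9. It performs the ring expansion on a plain, non-acidic cyclic silyl enol ether and reaches the aromatic oxidation level afterwards. Mono-silylation of each cis-diol of 5 (TBSCl, imidazole, DMF) should give 4,4′-(ethane-1,2-diyl)bis[2-(tert-butyldimethylsilyloxy)cyclopentan-1-ol] F1. Swern oxidation then gives the bis(α-silyloxy ketone) 4,4′-(ethane-1,2-diyl)bis[2-(tert-butyldimethylsilyloxy)cyclopentan-1-one] F2. Kinetic deprotonation on the CH2 side (LiN(CH(CH3)2)2, THF, −78 °C) and trapping with Me3SiCl gives 1,2-bis[4-(tert-butyldimethylsilyloxy)-3-(trimethylsilyloxy)cyclopent-2-en-1-yl]ethane F3. CHBr3/KOC(CH3)3 in pentane followed by warming expands each ring in the established way to 4,4′-(ethane-1,2-diyl)bis[2-bromo-6-(tert-butyldimethylsilyloxy)cyclohex-2-en-1-one] F4. TBSOTf/Et3N turns each enone into the dienol ether 1,2-bis[3-bromo-4,5-bis(tert-butyldimethylsilyloxy)cyclohexa-2,4-dien-1-yl]ethane F5, and DDQ in toluene dehydrogenates both cyclohexadienes to 9.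

2. Step 5. The second silylation may take the proton at the bridge-bearing ring carbon instead of a CH2 proton, or the diene may isomerise or undergo Diels–Alder dimerisation during work-up; the linearly conjugated or dimeric material cannot lead to 9. The fallback sets out from 6 and comes back at 7 in two stages under irreversible kinetic control. TBSCl/imidazole in DMF silylates only the enol hydroxyl and should give the stable enone 4,4′-(ethane-1,2-diyl)bis[2-(tert-butyldimethylsilyloxy)cyclopent-2-en-1-one] F6. Adding F6 to LiN(CH(CH3)2)2 in THF at −78 °C forms the cross-conjugated lithium dienolate by α′ deprotonation, and a TBSOTf quench at −78 °C gives 7 in a medium that no longer holds any base. The cold solution would go straight into step 6.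

3. Step 4. The tetraol dissolves poorly in CH2Cl2 and the enolic product can be captured by the activated sulfoxide, so the oxidation may stop part-way or give methylthiomethyl ethers. The fallback sets out from 4 and comes back at 6 without passing through 5. RuCl3-catalysed ketohydroxylation of both alkenes (KHSO5 as the triple salt 2KHSO5·KHSO4·K2SO4, NaHCO3, EtOAc/MeCN/H2O, rt) should give the bis-acyloin 4,4′-(ethane-1,2-diyl)bis(2-hydroxycyclopentan-1-one) F7. Cu(OAc)2 in aqueous acetic acid then oxidises each α-hydroxy ketone to the 1,2-dione 6.

**Further compounds**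
F1 | step 6 | 4,4′-(ethane-1,2-diyl)bis[2-(tert-butyldimethylsilyloxy)cyclopentan-1-ol], cis in each ring, mixture of stereoisomers | OC1CC(CCC2CC(O)C(O[Si](C)(C)C(C)(C)C)C2)CC1O[Si](C)(C)C(C)(C)C
F2 | step 6 | 4,4′-(ethane-1,2-diyl)bis[2-(tert-butyldimethylsilyloxy)cyclopentan-1-one], mixture of stereoisomers | O=C1CC(CCC2CC(=O)C(O[Si](C)(C)C(C)(C)C)C2)CC1O[Si](C)(C)C(C)(C)C
F3 | step 6 | 1,2-bis[4-(tert-butyldimethylsilyloxy)-3-(trimethylsilyloxy)cyclopent-2-en-1-yl]ethane, mixture of stereoisomers | C[Si](C)(C)OC1=CC(CCC2C=C(O[Si](C)(C)C)C(O[Si](C)(C)C(C)(C)C)C2)CC1O[Si](C)(C)C(C)(C)C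
F4 | step 6 | 4,4′-(ethane-1,2-diyl)bis[2-bromo-6-(tert-butyldimethylsilyloxy)cyclohex-2-en-1-one], mixture of stereoisomers | O=C1C(Br)=CC(CCC2C=C(Br)C(=O)C(O[Si](C)(C)C(C)(C)C)C2)CC1O[Si](C)(C)C(C)(C)C
F5 | step 6 | 1,2-bis[3-bromo-4,5-bis(tert-butyldimethylsilyloxy)cyclohexa-2,4-dien-1-yl]ethane | CC(C)(C)[Si](C)(C)OC1=C(O[Si](C)(C)C(C)(C)C)C(Br)=CC(CCC2C=C(Br)C(O[Si](C)(C)C(C)(C)C)=C(O[Si](C)(C)C(C)(C)C)C2)C1
F6 | step 5 | 4,4′-(ethane-1,2-diyl)bis[2-(tert-butyldimethylsilyloxy)cyclopent-2-en-1-one], mixture of stereoisomers | O=C1CC(CCC2CC(=O)C(O[Si](C)(C)C(C)(C)C)=C2)C=C1O[Si](C)(C)C(C)(C)C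
F7 | step 4 | 4,4′-(ethane-1,2-diyl)bis(2-hydroxycyclopentan-1-one), mixture of stereoisomers | O=C1CC(CCC2CC(=O)C(O)C2)CC1O
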